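The readings are calculated on assumed constants; the scatter is artificial.

**The task.** Elm is the flask you must carry to 8.0 h; birch has the same charge but less partner.

| setting | elm | birch | flask |
|---|---|---|---|
| substrate | 0.050 M | 0.050 M | 0.050 M |
| partner | 1.05 equiv | 0.70 equiv | 1.05 equiv |
| free catalyst | 9.9 mol% | 9.9 mol% | 9.9 mol% |
| second catalyst | 5 mol% | 5 mol% | 5 mol% |
| remark | the very flask that is asked about, followed so far | run made earlier |  |
| time |  |  | 8.0 h |

elm run (percent of the substrate charged)

| time / min | target / % | substrate / % | self-condensation product / % |
|---|---|---|---|
| 25.0 | 0.3 | 54.5 | 32.8 |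
| 50.0 | 0 | 36.5 | 45.0 |
| 80.0 | 0 | 27.0 | 50.6 |
| 90.0 | 0.9 | 26.2 | 53.9 |

birch run (percent of the substrate charged)

| time / h | target / % | substrate / % | self-condensation product / % |
|---|---|---|---|
| 1.33 | 1.3 | 28.4 | 53.7 |
| 3.00 | 1.8 | 17.2 | 64.7 |
| 4.00 | 1.2 | 16.4 | 65.7 |
| 6.00 | 1.8 | 14.8 | 72.6 |

(readings scatter by 1 percentage point)

* how much target the flask holds at 8.0 h, in percent of the substrate charged
* how much substrate the flask holds at 8.0 h, in percent of the substrate charged
* how much self-condensation product the flask holds at 8.0 h, in percent of the substrate charged
* concentration of partner at 8.0 h, in M

- in percentages every species weighs as the substrate in it: one self-condensation product counts as two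
- the numbers in the tables scatter with a standard deviation of 1 percentage point

**Mean rate.** Two substrate make one product, so divide the product's hourly gain by the square of the substrate. Elm gains 21 points between 25.0 min and 90.0 min. Replace the curve by the mean of its end readings, and you get 1.20 h⁻¹.

**The pool.** Call the pool whatever is neither product nor target: substrate plus the gap in the balance. In birch from 3.00 h on, substrate is 52.5% of the pool. Hold that share, and the pool falls with its own square, at 0.330 h⁻¹.

**First number.** Elm's pool at 90.0 min is 45.2%. Under that rule its reciprocal grows steadily, so I reckon a pool of 23.0% at 8.0 h. Birch's late target, scaled by partner, suggests 2.40% target, leaving 74.6% product.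

**Weak link.** A falling curve that flattens lies below its chord, so the mean of the ends overstates the substrate. For a pure second-order fall, the mean square is exactly the product of the end readings. That gives 1.36 h⁻¹, more than before. The pool constant, this figure times the squared share, is 0.376 h⁻¹. I commit to a pool of 21.5%, substrate 11.3%, target 2.40%, product 76.1% and partner 0.0513 M.

**The forecast.** It gives 2.5% target, 13.5% substrate, 70% product and 0.0505 M partner, noting “Birch levels off near 15% substrate by 6 h”. We part on product, where mine is higher.

**The flask.** It gives 3.94% target, 10.3% substrate, 76.1% product and 0.0505 M partner.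

    substrate + free catalyst ⇌ free catalyst + intermediate (K = 0.820, k = 90.0 L mol⁻¹ h⁻¹)
    partner + second catalyst + intermediate → second catalyst + target (k = 270 L² mol⁻² h⁻¹)
    2 substrate → self-condensation product (k = 14.0 L mol⁻¹ h⁻¹)

**Two clocks.** In the flask at 8.0 h, substrate's half-life into intermediate, by the forward step alone, is 1.6 h, short against that time, while intermediate's half-life toward target, by that step alone with the other concentrations as charged, is 20 h, long against it; substrate plus intermediate stands at 20.0%, against the 21.5% reckoned with the pool constant 0.376 h⁻¹. For the neighbour charged with 0.20 M substrate, that constant scaled by the charge gives a pool of 7.68% from the start, and at 8.00 h the neighbour holds less, 2.30% substrate plus intermediate, beside 20.2% target.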